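**Assumption (one line):** ring numbering is O1–O2–C3–C4=C5–C6; CIP analysis of the SMILES gives (3S,6S) with the 6‑OMe cis to the C3 side chain; the facial sense given for the catalyst in step 3 follows the usual shielding model of diarylprolinol silyl ethers, and the mirror‑image catalyst would be used if the sense proved opposite.

## The problem

6‑epi‑Chondrillin (11) is a monocyclic 3,6‑dihydro‑1,2‑dioxine with a CH2CO2Me arm on C3 and, on C6, a methoxy group and an unbranched hexadecyl chain, so the whole difficulty sits in the six ring atoms. The ring holds an O–O bond that will not survive phosphines, hydrides, hydrogenation or low‑valent metals, a cis double bond between two oxygenated allylic carbons, and a peroxyketal (C6) that ionises in acid. The β‑peroxy ester is also base‑labile: deprotonation at C2 expels O2 (retro‑Michael ring opening) and deprotonation at C3 starts a Kornblum–DeLaMare cleavage. There are two stereocentres, C3 (secondary C–OO) and C6 (fully substituted ketal). C6 is an anomeric centre that can be epimerised through the cyclic peroxycarbenium ion, and the cis isomer is the one that can place OMe pseudoaxial with both carbon substituents pseudoequatorial; C3 can therefore control C6, but nothing in the molecule controls C3. The real problem is thus the absolute configuration of a secondary carbon–peroxide bond, together with bringing in the O–O unit intact. The enabling feature is that O2 sits on C3 in a 1,3‑relation to the ester carbonyl (O2–C3–C2–C1=O), the retron of a conjugate addition, while O1 sits with OMe on C6, so that C6(OMe)–O1–O2H is an α‑methoxy hydroperoxide; the ring bond C4=C5 between these two carbons is the retron of a ring‑closing metathesis.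

## Retrosynthesis

**11 ⇒ 10 (C6–OMe bond, exchange).** The configuration at C6 is not planned for earlier. It is left to a final acid‑catalysed ketal exchange on the C6‑epimeric mixture 10, in which C3 decides. This removes one stereocentre from everything that precedes; the forward reaction must only leave C3 and the O–O bond alone.

**10 ⇒ 8 (via acid 9; oxidation level at C1).** The ester is taken back to the aldehyde 8, because only an aldehyde lets C2=C3 be activated as an iminium ion. The forward reaction is a mild oxidation and methylation that avoids base.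

**8 ⇒ 7 (cut C4=C5).** Ring‑closing metathesis is preferred over any carbonyl olefination because the six‑membered ring enforces the cis geometry without a Z‑selective reagent. The precursor 7 is an open‑chain dialkyl peroxide with one alkene on each side of the O–O bond. The forward reaction must close a ring through a vinyl group on a fully substituted carbon and must not reduce the peroxide.

**7 ⇒ 5 + 6 (cut O2–C3; key disconnection).** Cutting the C–O bond β to the carbonyl splits the molecule into the C19 hydroperoxy ketal 5 and the C5 dienal 6, whose phenyl group is sacrificial and later leaves as styrene. The neighbouring cut O1–C6 would first require an enantioenriched secondary hydroperoxide. The intramolecular version of the same O2–C3 closure would require a Z‑diene and a resolved ketal carbon. The forward reaction is an amine‑catalysed enantioselective peroxy‑Michael addition; it must be 1,4‑selective, stop at the peroxide stage and set C3. 5 may be racemic.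

**5 ⇒ 4 (cut C6–O1).** The α‑methoxy hydroperoxide is the adduct of H2O2 to the allenyl ether 4: protonation of the central allene carbon gives the 1‑methoxyallyl cation, which already carries the vinyl group needed for the metathesis. The precursor has no peroxide and no stereocentre.

**4 ⇒ 1 + 2 (cut C6–C7, via 3).** Alkylation of lithiated methoxyallene 3 with 1‑iodohexadecane 2 joins the chain to the future ketal carbon in one step from two commercial materials.

## Roads not taken

**Alternative 1:** cut both C–O bonds; [4+2] cycloaddition of singlet oxygen to the 1‑methoxydiene A1, giving the racemic dioxine A2. This is the most obvious route and is very short on paper. It has no element of absolute control, unless a chiral alkoxy group is used and later exchanged. The cis product needs the (5E) isomer of A1, which puts the hexadecyl chain "inside" and disfavours the s‑cis conformer. Ene reaction and [2+2] addition at the enol ether compete, and A1 itself requires a geometrically defined trisubstituted enol ether. The chosen plan sets C3 by catalysis and needs no diene geometry.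

**Alternative 2:** cut O1–C6; cyclisation of the (Z)‑γ‑hydroperoxy enone A3 to the dioxinol A4, then ketalisation with MeOH/H+. The ring closure is reliable, but the difficulty is only moved: A3 is an enantioenriched secondary allylic hydroperoxide next to a Z‑enone, and reaching it requires a resolution or a chirality‑transfer sequence on a linear, sensitive chain. The chosen plan is convergent and never carries a free secondary hydroperoxide.

**Alternative 3:** cut C3–C2; Lewis‑acid ionisation of the bis‑acetal dioxine A6 (from the Z‑enedial‑type compound A5, H2O2 and MeOH) and capture of the peroxycarbenium ion at C3 by the silyl ketene acetal of methyl acetate. A6 has two ionisable centres, and the ketal C6 should ionise faster than the acetal C3. The resulting cation is an allyl cation that can also be captured at C4. Absolute configuration would have to come from a chiral counter‑anion acting on a peroxycarbenium ion with no binding handle. The chosen plan forms the C3 stereocentre in a reaction with an established stereochemical model.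

Key step: step 3

## Route

Step 1
Reactants: 1 methoxyallene (1‑methoxypropa‑1,2‑diene); 2 1‑iodohexadecane
Product: 4 3‑methoxynonadeca‑1,2‑diene, via 1‑lithio‑1‑methoxyallene 3 (not isolated)
Conditions: n‑BuLi (1.05 equiv), THF, −40 °C; then 2, −40 °C → rt; NaHCO3 work‑up, basic alumina
Reagents that add atoms: none
Why: Alkoxyallenes are deprotonated cleanly at C1 (α to oxygen) and the lithio species is alkylated by primary iodides (SN2); no stereocentre is formed and the acid‑sensitive allenyl ether is handled under basic conditions.

Step 2
Reactants: 4 3‑methoxynonadeca‑1,2‑diene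
Product: 5 3‑hydroperoxy‑3‑methoxynonadec‑1‑ene (racemic)
Conditions: anhydrous H2O2 in Et2O (5 equiv), PPTS (5 mol%), BHT (trace), 0 °C; NaHCO3 work‑up
Reagents that add atoms: hydrogen peroxide, OO
Why: Acid‑catalysed Markovnikov addition of H2O2 to an enol ether: protonation of the central allene carbon gives the 1‑methoxyallyl cation, which is captured at the oxygen‑bearing carbon as in the addition of alcohols to alkoxyallenes. Excess H2O2 suppresses the bis‑adduct, and the new stereocentre is formed racemic on purpose.

Step 3
Reactants: 5 3‑hydroperoxy‑3‑methoxynonadec‑1‑ene (1.3 equiv); 6 (2E,4E)‑5‑phenylpenta‑2,4‑dienal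
Product: 7 (3S,4E)‑3‑[(3‑methoxynonadec‑1‑en‑3‑yl)peroxy]‑5‑phenylpent‑4‑enal (both epimers at the ketal carbon)
Conditions: (S)‑2‑{bis[3,5‑bis(trifluoromethyl)phenyl](trimethylsilyloxy)methyl}pyrrolidine (10 mol%), PhCO2H (10 mol%), toluene, 0 °C; rapid filtration through silica
Reagents that add atoms: none
Why: The secondary amine condenses with 6 to the E,s‑trans iminium ion, the terminal oxygen of hydroperoxide 5 adds to C3, and the β‑peroxy enamine is protonated at C2 and hydrolysed to 7 with release of the catalyst. The closest known reaction type is the amine‑catalysed enantioselective conjugate addition of hydroperoxides to enals, the first stage of the organocatalytic enal epoxidation, held here at the peroxide stage by the carboxylic acid co‑catalyst and low temperature so that C‑protonation of the enamine outruns its attack on the O–O bond. No ring is closed; the step forms the O2–C3 bond and thereby joins the C19 and C5 halves. C3 is the only new stereocentre and is set by the catalyst: the CAr2OSiMe3 group shields one face of the iminium ion and the hydroperoxide enters from the other, which for the (S)‑catalyst should give 3S. The ketal carbon of 5 is racemic and three atoms away from the forming bond, so both enantiomers should add at similar rates and give two C6 epimers of the same C3 configuration, which is all the later steps need. The step needs 1,4‑ over 1,6‑selectivity: attack at C5 would break the styrene conjugation and place a bulky tertiary peroxide on a benzylic carbon, whereas 1,4‑addition leaves the styrene intact. It also needs the adduct not to revert, which is why 7 is separated from the amine at once and used directly.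

Step 4
Reactants: 7 (3S,4E)‑3‑[(3‑methoxynonadec‑1‑en‑3‑yl)peroxy]‑5‑phenylpent‑4‑enal
Product: 8 2‑[(3S)‑6‑hexadecyl‑6‑methoxy‑3,6‑dihydro‑1,2‑dioxin‑3‑yl]acetaldehyde (both C6 epimers)
Conditions: Hoveyda–Grubbs second‑generation catalyst (5 mol%), CH2Cl2 (5 mM), 40 °C
Reagents that add atoms: none
Why: Ring‑closing metathesis between the vinyl group and the styrenyl alkene gives the six‑membered ring, in which C4=C5 can only be cis, and releases styrene. A phosphine‑free ruthenium alkylidene is chosen so that no phosphine is present to reduce the dialkyl peroxide; C3 is not touched.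

Step 5
Reactants: 8 2‑[(3S)‑6‑hexadecyl‑6‑methoxy‑3,6‑dihydro‑1,2‑dioxin‑3‑yl]acetaldehyde
Product: 10 methyl 2‑[(3S)‑6‑hexadecyl‑6‑methoxy‑3,6‑dihydro‑1,2‑dioxin‑3‑yl]acetate (both C6 epimers), via dioxinylacetic acid 9 (not isolated)
Conditions: NaClO2, NaH2PO4, 2‑methyl‑2‑butene, t‑BuOH/H2O, 0 °C; then TMSCHN2, toluene/MeOH, 0 °C
Reagents that add atoms: sodium chlorite, [Na+].[O-]Cl=O; trimethylsilyldiazomethane, C[Si](C)(C)C=[N+]=[N-]
Why: Pinnick oxidation and diazoalkane methylation are both free of base, so neither retro‑Michael opening nor Kornblum–DeLaMare cleavage is triggered, and dialkyl peroxides are inert to chlorite. Any OMe/OH exchange at the now cyclic ketal under the buffer is reversed in step 6.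

Step 6
Reactants: 10 methyl 2‑[(3S)‑6‑hexadecyl‑6‑methoxy‑3,6‑dihydro‑1,2‑dioxin‑3‑yl]acetate (both C6 epimers)
Product: 11 6‑epi‑chondrillin, methyl 2‑[(3S,6S)‑6‑hexadecyl‑6‑methoxy‑3,6‑dihydro‑1,2‑dioxin‑3‑yl]acetate
Conditions: CSA (10 mol%), anhydrous MeOH, 0 °C → rt; chromatography; recovered 6R component re‑subjected
Reagents that add atoms: methanol, CO
Why: Acid‑catalysed ketal exchange through the cyclic peroxycarbenium ion equilibrates C6 under control of C3. The 6S (cis) isomer can hold OMe pseudoaxial (anomeric effect) with the hexadecyl and CH2CO2Me groups pseudoequatorial and should therefore be favoured, probably only moderately, so the separated 6R material is recycled through the same conditions.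

## Compound list

1 | methoxyallene (1‑methoxypropa‑1,2‑diene) | COC=C=C | starting material
2 | 1‑iodohexadecane | CCCCCCCCCCCCCCCCI | starting material
3 | 1‑lithio‑1‑methoxyallene | [Li]C(OC)=C=C | intermediate (not isolated)
4 | 3‑methoxynonadeca‑1,2‑diene | CCCCCCCCCCCCCCCCC(OC)=C=C | intermediate
5 | 3‑hydroperoxy‑3‑methoxynonadec‑1‑ene (racemic) | CCCCCCCCCCCCCCCCC(OC)(OO)C=C | intermediate
6 | (2E,4E)‑5‑phenylpenta‑2,4‑dienal | O=C/C=C/C=C/c1ccccc1 | starting material
7 | (3S,4E)‑3‑[(3‑methoxynonadec‑1‑en‑3‑yl)peroxy]‑5‑phenylpent‑4‑enal (C6 epimers) | O=CC[C@H](OOC(OC)(CCCCCCCCCCCCCCCC)C=C)/C=C/c1ccccc1 | intermediate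
8 | 2‑[(3S)‑6‑hexadecyl‑6‑methoxy‑3,6‑dihydro‑1,2‑dioxin‑3‑yl]acetaldehyde (C6 epimers) | O=CC[C@H]1C=CC(OC)(CCCCCCCCCCCCCCCC)OO1 | intermediate
9 | 2‑[(3S)‑6‑hexadecyl‑6‑methoxy‑3,6‑dihydro‑1,2‑dioxin‑3‑yl]acetic acid (C6 epimers) | OC(=O)C[C@H]1C=CC(OC)(CCCCCCCCCCCCCCCC)OO1 | intermediate (not isolated)
10 | methyl 2‑[(3S)‑6‑hexadecyl‑6‑methoxy‑3,6‑dihydro‑1,2‑dioxin‑3‑yl]acetate (C6 epimers) | COC(=O)C[C@H]1C=CC(OC)(CCCCCCCCCCCCCCCC)OO1 | intermediate
11 | 6‑epi‑chondrillin, methyl 2‑[(3S,6S)‑6‑hexadecyl‑6‑methoxy‑3,6‑dihydro‑1,2‑dioxin‑3‑yl]acetate | CCCCCCCCCCCCCCCC[C@@]1(OC)C=C[C@H](CC(=O)OC)OO1 | target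

## Step count and risks

Total step count: 6. Longest linear sequence: 6 steps (1 → 4 → 5 → 7 → 8 → 10 → 11); 2 and 6 are commercial.

**Step 3 (key step).** The most likely failure is slow addition of the fully substituted, bulky hydroperoxide, so that reversal of the addition or collapse of the peroxy‑enamine onto the O–O bond (epoxide formation) overtakes productive turnover and lowers conversion and enantiopurity. The fallback inverts the order of union, sets out from 6 and 4 and comes back at 10. The small reagent 2‑hydroperoxy‑2‑methoxypropane F1 (from 2‑methoxypropene and H2O2) is added to 6 under the same amine catalysis to give (S,E)‑3‑[(2‑methoxypropan‑2‑yl)peroxy]‑5‑phenylpent‑4‑enal F2. Pinnick oxidation and TMSCHN2 give methyl (S,E)‑3‑[(2‑methoxypropan‑2‑yl)peroxy]‑5‑phenylpent‑4‑enoate F3, and aqueous acetic acid in THF frees methyl (S,E)‑3‑hydroperoxy‑5‑phenylpent‑4‑enoate F4. PPTS‑catalysed addition of F4 across allene 4 then forms the O1–C6 bond and gives methyl (3S,4E)‑3‑[(3‑methoxynonadec‑1‑en‑3‑yl)peroxy]‑5‑phenylpent‑4‑enoate F5, whose ring‑closing metathesis gives 10.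

**Step 4.** The likely failures are reductive or fragmentative attack of ruthenium on the O–O bond, and failure of the vinyl group on the fully substituted, doubly oxygenated carbon to enter the catalytic cycle, leading to oligomerisation through the styrenyl end. The fallback gives up metathesis and closes the ring at O1–C6; it sets out from 6 by way of F2 and F3 and comes back at 11. Ozonolysis of F3 (O3, CH2Cl2, −78 °C; Me2S) gives methyl (S)‑3‑[(2‑methoxypropan‑2‑yl)peroxy]‑4‑oxobutanoate F6. A Wittig reaction under neutral conditions with 1‑(triphenyl‑λ5‑phosphanylidene)octadecan‑2‑one F7 (from methylenetriphenylphosphorane and methyl heptadecanoate) gives methyl (3S,4E)‑3‑[(2‑methoxypropan‑2‑yl)peroxy]‑6‑oxodocos‑4‑enoate F8. Aqueous acetic acid frees methyl (3S,4E)‑3‑hydroperoxy‑6‑oxodocos‑4‑enoate F9. Irradiation equilibrates the enone geometry, the Z isomer A3 is drained from the photo‑equilibrium as the dioxinol A4, and CSA in methanol converts A4 into 11.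

**Step 2.** The likely failures are capture of the methoxyallyl cation at its terminal carbon, a second addition (bis‑peroxide or gem‑dihydroperoxide), and radical allylic transposition of the tertiary hydroperoxide on standing. The fallback replaces the irreversible allene addition by an equilibrium ketal exchange; it sets out from 4 and comes back at 5. PPTS‑catalysed addition of methanol to 4 gives the storable ketal 3,3‑dimethoxynonadec‑1‑ene F10, and exchange of one methoxy group of F10 with ethereal H2O2 under acid catalysis gives 5.

**Step 6.** The likely failure is an equilibrium that lies too close to parity, so that recycling becomes laborious, with slow loss through capture of the allyl‑type cation at C4 on long exposure to acid. The fallback replaces thermodynamic by kinetic control; it sets out from 10 and comes back at 11 with no new compound. Ionisation with TMSOTf in CH2Cl2 at −78 °C in the presence of MeOSiMe3 should lead to pseudoaxial capture of the peroxycarbenium ion in the half‑chair that keeps the C3 arm pseudoequatorial, which delivers OMe cis to the arm.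

## Further compounds

F1 | step 3 | 2‑hydroperoxy‑2‑methoxypropane | COC(C)(C)OO
F2 | step 3 | (S,E)‑3‑[(2‑methoxypropan‑2‑yl)peroxy]‑5‑phenylpent‑4‑enal | O=CC[C@H](OOC(C)(C)OC)/C=C/c1ccccc1
F3 | step 3 | methyl (S,E)‑3‑[(2‑methoxypropan‑2‑yl)peroxy]‑5‑phenylpent‑4‑enoate | COC(=O)C[C@H](OOC(C)(C)OC)/C=C/c1ccccc1
F4 | step 3 | methyl (S,E)‑3‑hydroperoxy‑5‑phenylpent‑4‑enoate | COC(=O)C[C@H](OO)/C=C/c1ccccc1
F5 | step 3 | methyl (3S,4E)‑3‑[(3‑methoxynonadec‑1‑en‑3‑yl)peroxy]‑5‑phenylpent‑4‑enoate | COC(=O)C[C@H](OOC(OC)(CCCCCCCCCCCCCCCC)C=C)/C=C/c1ccccc1
F6 | step 4 | methyl (S)‑3‑[(2‑methoxypropan‑2‑yl)peroxy]‑4‑oxobutanoate | COC(=O)C[C@H](OOC(C)(C)OC)C=O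
F7 | step 4 | 1‑(triphenyl‑λ5‑phosphanylidene)octadecan‑2‑one | CCCCCCCCCCCCCCCCC(=O)C=P(c1ccccc1)(c1ccccc1)c1ccccc1
F8 | step 4 | methyl (3S,4E)‑3‑[(2‑methoxypropan‑2‑yl)peroxy]‑6‑oxodocos‑4‑enoate | COC(=O)C[C@H](OOC(C)(C)OC)/C=C/C(=O)CCCCCCCCCCCCCCCC
F9 | step 4 | methyl (3S,4E)‑3‑hydroperoxy‑6‑oxodocos‑4‑enoate | COC(=O)C[C@H](OO)/C=C/C(=O)CCCCCCCCCCCCCCCC
F10 | step 2 | 3,3‑dimethoxynonadec‑1‑ene | CCCCCCCCCCCCCCCCC(OC)(OC)C=C
F0 | step 6 | none | none
A1 | alternative 1 | methyl (3E,5E)‑6‑methoxydocosa‑3,5‑dienoate | COC(=O)C/C=C/C=C(OC)\CCCCCCCCCCCCCCCC
A2 | alternative 1 | methyl 2‑(6‑hexadecyl‑6‑methoxy‑3,6‑dihydro‑1,2‑dioxin‑3‑yl)acetate (racemic) | CCCCCCCCCCCCCCCCC1(OC)C=CC(CC(=O)OC)OO1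
A3 | alternative 2 | methyl (3S,4Z)‑3‑hydroperoxy‑6‑oxodocos‑4‑enoate | CCCCCCCCCCCCCCCCC(=O)/C=C\[C@@H](OO)CC(=O)OC
A4 | alternative 2 | methyl 2‑[(3S)‑6‑hexadecyl‑6‑hydroxy‑3,6‑dihydro‑1,2‑dioxin‑3‑yl]acetate | CCCCCCCCCCCCCCCCC1(O)C=C[C@H](CC(=O)OC)OO1
A5 | alternative 3 | (Z)‑4‑oxoicos‑2‑enal | O=C/C=C\C(=O)CCCCCCCCCCCCCCCC
A6 | alternative 3 | 6‑hexadecyl‑3,6‑dimethoxy‑3,6‑dihydro‑1,2‑dioxine | COC1C=CC(OC)(CCCCCCCCCCCCCCCC)OO1
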